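## Retrosynthetic overview

- Labels: the upper flavan has rings A (dioxygenated benzo ring), C (pyran) and B (catechol), with locants marked U; the EGCG part has rings D (benzo), F (pyran), E (pyrogallol) and G (galloyl), with locants marked L. The last disconnection is global hydrogenolysis of twelve benzyl ethers (15 ⇐ 14).
- Key disconnection: ring C is opened at C-2U–C-3U and the interflavan bond C-4U–C-8L is cut in the same operation. This leads back to the racemic α-acetoxy ether 7 (O-1U–C-2U in place, C-3U=C-4U present as an ortho-vinyl group) and octa-O-benzyl-EGCG 11. Forward, it is a chiral-acid-catalysed Prins/Friedel–Crafts cascade.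
- Enabling feature: in ring C, C-2U is an acetal-level carbon between O-1U and ring B, and C-4U is a doubly benzylic carbon between ring A (donors O-5U, O-7U, O-1U) and C-8L of ring D. Ring C therefore maps onto an aryloxycarbenium ion (O-1U=C-2U) plus a styrene (C-3U=C-4U), and the C-4U cation left by the closure is the electrophile that ring D needs.
- 7 ⇐ aryl ester 5 (reductive acetylation) ⇐ vinylphenol 3 + acid 4; 3 ⇐ phenol 1 by ortho-formylation and Wittig methylenation; 11 ⇐ penta-O-benzyl-epigallocatechin 9 + tri-O-benzylgallic acid 10 (esterification); 9 ⇐ (−)-epigallocatechin 8 (benzylation of the five phenols).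
- Ring order: rings A, B, D, E, F and G are bought intact (1, 4, 8, 10); ring C is the only ring made, in step 7, and the two halves are joined in the same step.

Key step: step 7

Remark: the sense of induction of the chiral acid cannot be derived from precedent for this cation; the catalyst enantiomer that leads to (2S) at C-2U is to be identified on a model ether.

## Route

Step 1
Reactants: 1 3,5-bis(benzyloxy)phenol
Product: 2 2,4-bis(benzyloxy)-6-hydroxybenzaldehyde
Conditions: MgCl2, Et3N, (CH2O)n, MeCN, reflux; aq. HCl work-up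
Reagents that add atoms: paraformaldehyde (formaldehyde source), C=O
Why: Magnesium-phenoxide-directed ortho-formylation (Casnati–Skattebøl reaction) delivers formaldehyde only ortho to the free OH, the two ortho positions of 1 are equivalent, and a second formaldehyde oxidises the benzylic alkoxide to the aldehyde; no stereocenter is formed.

Step 2
Reactants: 2 2,4-bis(benzyloxy)-6-hydroxybenzaldehyde
Product: 3 3,5-bis(benzyloxy)-2-ethenylphenol
Conditions: Ph3PCH3Br (2.5 equiv), KOtBu (2.5 equiv), THF, 0 °C → rt; aq. NH4Cl work-up, used promptly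
Reagents that add atoms: methyltriphenylphosphonium bromide, C[P+](c1ccccc1)(c1ccccc1)c1ccccc1.[Br-]
Why: Wittig methylenation, which tolerates the free phenol as its phenoxide when excess ylide is used; no stereocenter is formed.

Step 3
Reactants: 3 3,5-bis(benzyloxy)-2-ethenylphenol; 4 3,4-bis(benzyloxy)benzoic acid
Product: 5 3,5-bis(benzyloxy)-2-ethenylphenyl 3,4-bis(benzyloxy)benzoate
Conditions: EDC·HCl, DMAP (cat.), CH2Cl2, 0 °C → rt
Reagents that add atoms: none
Why: Steglich esterification under neutral, acid-free conditions that spare the acid-sensitive electron-rich styrene; no stereocenter is formed.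

Step 4
Reactants: 5 3,5-bis(benzyloxy)-2-ethenylphenyl 3,4-bis(benzyloxy)benzoate
Product: 7 rac-[3,5-bis(benzyloxy)-2-ethenylphenoxy][3,4-bis(benzyloxy)phenyl]methyl acetate, via aluminium hemiacetal 6 (not isolated)
Conditions: iBu2AlH (DIBAL-H), CH2Cl2, −78 °C; then pyridine, DMAP, Ac2O, −78 → −20 °C; aq. potassium sodium tartrate work-up; used crude or after Et3N-deactivated SiO2
Reagents that add atoms: acetic anhydride, CC(=O)OC(C)=O
Why: DIBAL-H reductive acetylation of an ester: the tetrahedral aluminium hemiacetal 6 should persist at −78 °C (the same stability lets hydride reductions of aryl esters and of dihydrocoumarin-type lactones stop at the aldehyde or lactol level) and is O-acetylated in situ to the α-acetoxy ether, the standard oxocarbenium precursor of segment-coupling Prins cyclizations; the acetal carbon is formed racemic, which is of no consequence because it becomes planar in step 7.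

Step 5
Reactants: 8 (−)-epigallocatechin
Product: 9 (2R,3R)-5,7-bis(benzyloxy)-2-[3,4,5-tris(benzyloxy)phenyl]chroman-3-ol (penta-O-benzyl-epigallocatechin)
Conditions: BnBr (5.5 equiv), K2CO3 (6 equiv), degassed DMF, 0 °C → rt, Ar, dark
Reagents that add atoms: benzyl bromide, BrCc1ccccc1
Why: Williamson etherification of the five phenols with a carbonate base that does not deprotonate the secondary 3-OH and, at or below room temperature under argon, should neither oxidise the pyrogallol ring nor epimerise C-2L, so the (2R,3R) centres of the chiral pool are carried through unchanged.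

Step 6
Reactants: 9 penta-O-benzyl-epigallocatechin; 10 3,4,5-tris(benzyloxy)benzoic acid
Product: 11 (2R,3R)-5,7-bis(benzyloxy)-2-[3,4,5-tris(benzyloxy)phenyl]chroman-3-yl 3,4,5-tris(benzyloxy)benzoate (octa-O-benzyl-EGCG)
Conditions: 10 (1.5 equiv), EDC·HCl, DMAP, CH2Cl2, rt
Reagents that add atoms: none
Why: Steglich esterification of the free 3-OH with the protected gallic acid, the standard way to benzylated flavan-3-ol gallates; the C-3L–O bond is not touched, so the (2R,3R) configuration is retained.

Step 7
Reactants: 7 rac-[3,5-bis(benzyloxy)-2-ethenylphenoxy][3,4-bis(benzyloxy)phenyl]methyl acetate; 11 octa-O-benzyl-EGCG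
Product: 14 (2R,3R)-5,7-bis(benzyloxy)-8-{(2S,4R)-5,7-bis(benzyloxy)-2-[3,4-bis(benzyloxy)phenyl]chroman-4-yl}-2-[3,4,5-tris(benzyloxy)phenyl]chroman-3-yl 3,4,5-tris(benzyloxy)benzoate, via aryloxycarbenium ion 12 (not isolated), via flavan-4-yl cation 13 (not isolated)
Conditions: IDPi (BINOL-derived N-triflyl imidodiphosphorimidate Brønsted acid, 5 mol%) of the enantiomeric series that gives (2S)-13, 11 (2 equiv), 5 Å MS, CH2Cl2, −60 → −30 °C, slow addition of 7; Et3N quench
Reagents that add atoms: none
Why: Proposed new method: the chiral acid protonates the acetate carbonyl of racemic 7 so that acetic acid (a far better leaving group than the aryloxide) departs and the planar aryloxycarbenium ion 12 is held as a contact ion pair with the chiral anion; the ortho-vinyl group then attacks C-2U in a 6-endo-trig Prins closure of ring C (C-2U–C-3U bond), and the resulting flavan-4-yl cation 13, stabilised by O-5U, O-7U and O-1U of ring A, is intercepted at C-4U by C-8L of ring D of 11 in a Friedel–Crafts step that returns the proton to the catalyst. The closest known reaction types are the Lewis-acid Prins cyclization of ester-derived α-acetoxy ethers, the Prins/Friedel–Crafts three-component synthesis of 4-aryltetrahydropyrans, confined-acid-catalysed asymmetric Prins cyclizations of aldehydes with homoallylic alcohols, and the acid-mediated C-4 to C-8 coupling of flavanyl cations with benzylated flavan-3-ols; new here are the phenol-derived oxocarbenium ion, the styrene as the olefin and the termination by a flavan-3-ol arene. C-2U is set by the chiral counteranion, which shields one enantiotopic face of 12 (both enantiomers of 7 converge on the same cation), and C-4U is set by the substrate: the arene adds pseudoaxially to the half-chair cation anti to the pseudo-equatorial 2-aryl group, reinforced by peri strain with the 5-benzyloxy group, which should give the 2,4-trans (2S,4R) array. The step needs chemoselective ionisation (acetate versus aryloxide, secured by the leaving-group difference), cyclization faster than intermolecular capture of 12 (secured by the adjacent, highly nucleophilic 2,4,6-trioxygenated styrene), attack by C-8L and not C-6L (C-8L is the more nucleophilic and less hindered position of 5,7-di-O-benzyl flavan-3-ols) and suppression of oligomers (excess 11). Loss of a proton from 13 would only give the 2H-chromene, which re-enters as 13 on reprotonation at C-3U, and because 11 is enantiopure any adduct of the minor C-2U enantiomer is a diastereomer that chromatography should remove.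

Step 8
Reactants: 14 dodeca-O-benzyl dimer from step 7
Product: 15 (2R,3R)-8-[(2S,4R)-2-(3,4-dihydroxyphenyl)-5,7-dihydroxychroman-4-yl]-5,7-dihydroxy-2-(3,4,5-trihydroxyphenyl)chroman-3-yl 3,4,5-trihydroxybenzoate (CNP0190017.1)
Conditions: H2 (1 atm), Pd(OH)2/C, THF/MeOH/H2O, rt; filtration under Ar, lyophilisation
Reagents that add atoms: none
Why: Catalytic hydrogenolysis of the twelve O-benzyl ethers under neutral conditions, as used for benzylated proanthocyanidin gallates, should leave the ring C and ring F benzylic C–O bonds, the C-4U–C-8L bond, the ester and all four stereocenters untouched.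

## Compound list

1 | 3,5-bis(benzyloxy)phenol | Oc1cc(OCc2ccccc2)cc(OCc2ccccc2)c1 | starting material
2 | 2,4-bis(benzyloxy)-6-hydroxybenzaldehyde | O=Cc1c(O)cc(OCc2ccccc2)cc1OCc1ccccc1 | intermediate
3 | 3,5-bis(benzyloxy)-2-ethenylphenol | C=Cc1c(O)cc(OCc2ccccc2)cc1OCc1ccccc1 | intermediate
4 | 3,4-bis(benzyloxy)benzoic acid | O=C(O)c1ccc(OCc2ccccc2)c(OCc2ccccc2)c1 | starting material
5 | 3,5-bis(benzyloxy)-2-ethenylphenyl 3,4-bis(benzyloxy)benzoate | C=Cc1c(OC(=O)c2ccc(OCc3ccccc3)c(OCc3ccccc3)c2)cc(OCc2ccccc2)cc1OCc1ccccc1 | intermediate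
6 | diisobutylaluminium alkoxide of the hemiacetal [3,5-bis(benzyloxy)-2-ethenylphenoxy][3,4-bis(benzyloxy)phenyl]methanol (racemic) | C=Cc1c(OC(O[Al](CC(C)C)CC(C)C)c2ccc(OCc3ccccc3)c(OCc3ccccc3)c2)cc(OCc2ccccc2)cc1OCc1ccccc1 | intermediate
7 | rac-[3,5-bis(benzyloxy)-2-ethenylphenoxy][3,4-bis(benzyloxy)phenyl]methyl acetate | CC(=O)OC(Oc1cc(OCc2ccccc2)cc(OCc2ccccc2)c1C=C)c1ccc(OCc2ccccc2)c(OCc2ccccc2)c1 | intermediate
8 | (−)-epigallocatechin, (2R,3R) | O[C@@H]1Cc2c(O)cc(O)cc2O[C@@H]1c1cc(O)c(O)c(O)c1 | starting material
9 | (2R,3R)-5,7-bis(benzyloxy)-2-[3,4,5-tris(benzyloxy)phenyl]chroman-3-ol | O[C@@H]1Cc2c(OCc3ccccc3)cc(OCc3ccccc3)cc2O[C@@H]1c1cc(OCc2ccccc2)c(OCc2ccccc2)c(OCc2ccccc2)c1 | intermediate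
10 | 3,4,5-tris(benzyloxy)benzoic acid | O=C(O)c1cc(OCc2ccccc2)c(OCc2ccccc2)c(OCc2ccccc2)c1 | starting material
11 | (2R,3R)-5,7-bis(benzyloxy)-2-[3,4,5-tris(benzyloxy)phenyl]chroman-3-yl 3,4,5-tris(benzyloxy)benzoate | O=C(O[C@@H]1Cc2c(OCc3ccccc3)cc(OCc3ccccc3)cc2O[C@@H]1c1cc(OCc2ccccc2)c(OCc2ccccc2)c(OCc2ccccc2)c1)c1cc(OCc2ccccc2)c(OCc2ccccc2)c(OCc2ccccc2)c1 | intermediate
12 | O-[3,5-bis(benzyloxy)-2-ethenylphenyl] oxocarbenium ion of 3,4-bis(benzyloxy)benzaldehyde (chiral counteranion) | C=Cc1c([O+]=Cc2ccc(OCc3ccccc3)c(OCc3ccccc3)c2)cc(OCc2ccccc2)cc1OCc1ccccc1 | intermediate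
13 | (2S)-5,7-bis(benzyloxy)-2-[3,4-bis(benzyloxy)phenyl]chroman-4-ylium ion (chiral counteranion) | [CH+]1C[C@@H](c2ccc(OCc3ccccc3)c(OCc3ccccc3)c2)Oc2cc(OCc3ccccc3)cc(OCc3ccccc3)c21 | intermediate
14 | (2R,3R)-5,7-bis(benzyloxy)-8-{(2S,4R)-5,7-bis(benzyloxy)-2-[3,4-bis(benzyloxy)phenyl]chroman-4-yl}-2-[3,4,5-tris(benzyloxy)phenyl]chroman-3-yl 3,4,5-tris(benzyloxy)benzoate | O=C(O[C@@H]1Cc2c(OCc3ccccc3)cc(OCc3ccccc3)c([C@@H]3C[C@@H](c4ccc(OCc5ccccc5)c(OCc5ccccc5)c4)Oc4cc(OCc5ccccc5)cc(OCc5ccccc5)c43)c2O[C@@H]1c1cc(OCc2ccccc2)c(OCc2ccccc2)c(OCc2ccccc2)c1)c1cc(OCc2ccccc2)c(OCc2ccccc2)c(OCc2ccccc2)c1 | intermediate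
15 | (2R,3R)-8-[(2S,4R)-2-(3,4-dihydroxyphenyl)-5,7-dihydroxychroman-4-yl]-5,7-dihydroxy-2-(3,4,5-trihydroxyphenyl)chroman-3-yl 3,4,5-trihydroxybenzoate | O=C(O[C@@H]1Cc2c(O)cc(O)c([C@@H]3C[C@@H](c4ccc(O)c(O)c4)Oc4cc(O)cc(O)c43)c2O[C@@H]1c1cc(O)c(O)c(O)c1)c1cc(O)c(O)c(O)c1 | target

## Step count and risks

Total step count: 8. Longest linear sequence: 6 (steps 1, 2, 3, 4, 7, 8).

The three steps most likely to fail:

**Step 7 (Proposed new method).** The processes that may defeat it are:
- poor enantiofacial discrimination at C-2U, because the benzyl-laden ion pair may fit the chiral anion badly;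
- capture of cation 12 by the arene of 11 before ring closure;
- protonation of the styrene ahead of ionisation of the acetate;
- over-alkylation of the product to oligomers.

The fallback uses known chemistry and sets C-2U before the coupling. It sets out from compound 11, which is kept as the nucleophile, and builds the electrophile apart from it. Commercial 5,7-dihydroxy-4H-chromen-4-one is benzylated (BnBr, K2CO3, DMF, 70 °C) to 5,7-bis(benzyloxy)-4H-chromen-4-one F1. A catalytic asymmetric conjugate addition of [3,4-bis(benzyloxy)phenyl]boronic acid to F1 (Pd(OCOCF3)2 with a chiral tert-butyl pyridine–oxazoline ligand, the enantiomer chosen for the 2S product) should give (2S)-5,7-bis(benzyloxy)-2-[3,4-bis(benzyloxy)phenyl]chroman-4-one F2. Reduction with NaBH4 (THF/MeOH, 0 °C) should give the 2,4-cis alcohol (2S,4S)-5,7-bis(benzyloxy)-2-[3,4-bis(benzyloxy)phenyl]chroman-4-ol F3. Ionisation of F3 with BF3·OEt2 (CH2Cl2, −78 → −40 °C) in the presence of excess 11 generates the same cation 13, which is captured at C-8L trans to the 2-aryl group. The fallback comes back to the route at compound 14.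

**Step 4.** The aluminium hemiacetal 6 may collapse with loss of the aluminium aryloxide before it is acetylated, and the very ionisable acetate 7 may decompose on silica. The fallback builds the α-acyloxy ether by O-alkylation instead of ester reduction and sets out from compound 3. Commercial 3,4-bis(benzyloxy)benzaldehyde and pivaloyl chloride (ZnCl2 cat., CH2Cl2, 0 °C) should add to give racemic chloro[3,4-bis(benzyloxy)phenyl]methyl 2,2-dimethylpropanoate F4. Alkylation of the phenoxide of 3 with F4 (K2CO3, DMF, 0 °C → rt) should give racemic [3,5-bis(benzyloxy)-2-ethenylphenoxy][3,4-bis(benzyloxy)phenyl]methyl 2,2-dimethylpropanoate F5; the hindered pivaloyl carbonyl disfavours acyl transfer to the phenoxide, and the pivalate should be more robust on silica than the acetate. F5 takes the place of 7 in step 7: the acid protonates the ester carbonyl, non-basic pivalic acid leaves, and the same cation 12 results. The fallback comes back to the route at compound 14.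

**Step 2.** Olefination of the phenoxide-deactivated aldehyde may be slow, and the free, electron-rich vinylphenol may oligomerise under traces of acid during isolation. The fallback inverts the order so that the free vinylphenol is never handled, and sets out from compound 2. Steglich esterification of 2 with acid 4 (EDC·HCl, DMAP, CH2Cl2) gives 3,5-bis(benzyloxy)-2-formylphenyl 3,4-bis(benzyloxy)benzoate F6, in which the aldehyde is no longer conjugated to a phenoxide. Salt-free Wittig methylenation at −78 °C (Ph3PCH3Br, NaN(SiMe3)2, THF; 1.05 equiv of ylide, aldehyde far faster than the hindered aryl ester) then gives the styrene. The fallback comes back to the route at compound 5.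

Further compounds
F1 | step 7 | 5,7-bis(benzyloxy)-4H-chromen-4-one | O=c1ccoc2cc(OCc3ccccc3)cc(OCc3ccccc3)c12
F2 | step 7 | (2S)-5,7-bis(benzyloxy)-2-[3,4-bis(benzyloxy)phenyl]chroman-4-one | O=C1C[C@@H](c2ccc(OCc3ccccc3)c(OCc3ccccc3)c2)Oc2cc(OCc3ccccc3)cc(OCc3ccccc3)c21
F3 | step 7 | (2S,4S)-5,7-bis(benzyloxy)-2-[3,4-bis(benzyloxy)phenyl]chroman-4-ol | O[C@H]1C[C@@H](c2ccc(OCc3ccccc3)c(OCc3ccccc3)c2)Oc2cc(OCc3ccccc3)cc(OCc3ccccc3)c21
F4 | step 4 | chloro[3,4-bis(benzyloxy)phenyl]methyl 2,2-dimethylpropanoate (racemic) | CC(C)(C)C(=O)OC(Cl)c1ccc(OCc2ccccc2)c(OCc2ccccc2)c1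
F5 | step 4 | [3,5-bis(benzyloxy)-2-ethenylphenoxy][3,4-bis(benzyloxy)phenyl]methyl 2,2-dimethylpropanoate (racemic) | CC(C)(C)C(=O)OC(Oc1cc(OCc2ccccc2)cc(OCc2ccccc2)c1C=C)c1ccc(OCc2ccccc2)c(OCc2ccccc2)c1
F6 | step 2 | 3,5-bis(benzyloxy)-2-formylphenyl 3,4-bis(benzyloxy)benzoate | O=Cc1c(OC(=O)c2ccc(OCc3ccccc3)c(OCc3ccccc3)c2)cc(OCc2ccccc2)cc1OCc1ccccc1
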